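A direct plan would convert isovanillin A1 by Baeyer–Villiger oxidation into 3-hydroxy-4-methoxyphenyl formate A2 and solvolyse it to 4-methoxybenzene-1,3-diol A3, acylate A3 with 3,4,5-trimethoxyphenylacetic acid A4 in BF3·OEt2 to deoxybenzoin A5, and in the same pot carry A5 through enaminone A6 into the target by a Vilsmeier-type one-carbon insertion and ring closure.
Its weakest steps would be:
- the oxidation/solvolysis run-up from A1 through A2: two operations that build no skeletal bond, only to reach the simple, air-sensitive diol A3, which has to be carried on crude;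
- the Friedel–Crafts acylation of the unprotected diol A3 with acid A4 in hot neat Lewis acid: one of three open ring positions must react, against O-acylation and tarring of the oxidation-prone arene;
- the telescoped formylation/cyclisation of A5 with a free 7-OH: three bonds (C4–C4a, C2–C3, O1–C2) would be made without purification, with O-formylation or O-sulfonylation and boron chelates as competitors.

**Retrosynthetic overview**
- Feature used: the C3–C1' bond that holds ring B on C3 of pyranone ring C, next to an unsubstituted C2. A 3-arylchromone is a chalcone whose aryl group has moved from C-β (future C2) to C-α (future C3).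
- Key disconnection: C3–C1' by an oxidative 1,2-aryl shift of chalcone 7 with trivalent thallium, then O1–C2 by acid closure of the resulting β-keto acetal in the same flask. C2–C3 comes from a Claisen–Schmidt condensation of ketone 5 with aldehyde 6.
- Ring order: rings A and B are bought; ring C closes last, only after the skeleton has been rearranged. O1 is put on acetovanillone 1 by ketone-directed C–H hydroxylation.
- Weak steps avoided: no Baeyer–Villiger run-up and no free electron-rich diol (ring A carries its acyl group throughout); no Friedel–Crafts regiochemistry (the acyl carbon is in place from the start); no one-carbon insertion on a free phenol (both phenols stay as methoxymethyl (MOM) ethers until the final acid stage, which also removes them).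

Key step: step 4

Remark: the target has no stereocentre; 8 and 9 are racemic, 10 is a racemic diastereomer mixture, and these stereocentres are destroyed within step 4.

**Step 1**
Reactants: 1 acetovanillone (1-(4-hydroxy-3-methoxyphenyl)ethan-1-one)
Product: 4 1-(2,4-dihydroxy-5-methoxyphenyl)ethan-1-one, via aryl trifluoroacetate 2 (not isolated), via bis(trifluoroacetate) 3 (not isolated)
Conditions: Pd(OAc)2 (5 mol %), K2S2O8 (2 equiv), CF3CO2H/(CF3CO)2O 9:1, rt to 50 °C; then H2O, rt
Reagents that add atoms: trifluoroacetic acid, OC(=O)C(F)(F)F (supplies the new phenolic oxygen)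
Why: Ketone-directed ortho C–H hydroxylation of an aryl ketone catalysed by divalent palladium: the phenol is masked in situ as its trifluoroacetate, the acetyl oxygen directs cyclopalladation to the unhindered C6–H (para to OMe) and not to C2–H between acetyl and OMe, persulfate oxidises the palladacycle to tetravalent palladium, and C–O reductive elimination gives an aryl trifluoroacetate that resists over-oxidation and is hydrolysed on work-up.

**Step 2**
Reactants: 4 1-(2,4-dihydroxy-5-methoxyphenyl)ethan-1-one
Product: 5 1-[5-methoxy-2,4-bis(methoxymethoxy)phenyl]ethan-1-one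
Conditions: NaH (2.2 equiv), DMF, 0 °C; MOMCl (2.5 equiv), 0 °C to rt
Reagents that add atoms: chloromethyl methyl ether, COCCl
Why: Williamson-type O-alkylation of both phenoxides, in which preforming the disodium salt breaks the hydrogen bond of the 2-OH to the carbonyl so that this chelated phenol is alkylated as well.

**Step 3**
Reactants: 5 1-[5-methoxy-2,4-bis(methoxymethoxy)phenyl]ethan-1-one; 6 3,4,5-trimethoxybenzaldehyde
Product: 7 (E)-1-[5-methoxy-2,4-bis(methoxymethoxy)phenyl]-3-(3,4,5-trimethoxyphenyl)prop-2-en-1-one
Conditions: 50% aq KOH, EtOH, rt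
Reagents that add atoms: none
Why: Claisen–Schmidt condensation of the ketone enolate with the non-enolisable aldehyde, followed by E1cB dehydration to the conjugated (E)-enone under thermodynamic control; the MOM ethers are stable to base and, with no free 2'-OH, no flavanone can form.

**Step 4**
Reactants: 7 (E)-1-[5-methoxy-2,4-bis(methoxymethoxy)phenyl]-3-(3,4,5-trimethoxyphenyl)prop-2-en-1-one
Product: 11 7-hydroxy-6-methoxy-3-(3,4,5-trimethoxyphenyl)-4H-chromen-4-one, via keto acetal 8 (not isolated), via phenolic keto acetal 9 (not isolated), via 2-methoxyisoflavanone 10 (not isolated)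
Conditions: Tl(NO3)3·3H2O (1.2 equiv), MeOH/CH2Cl2 5:1, rt; filter TlNO3; then 10% aq HCl, MeOH, reflux
Reagents that add atoms: none
Why: Mechanism: methanol adds to C-β of the enone while trivalent thallium bonds to C-α; monovalent thallium then leaves as the 3,4,5-trimethoxyphenyl group shifts from C-β to C-α through a phenonium ion, and methanol traps the methoxy-stabilised oxocarbenium ion at C-β to give β-keto acetal 8, so that C3–C1' is formed and the old C2–C1' bond is broken. The closest known reaction type is the thallium nitrate oxidative rearrangement of chalcones to 1,2-diaryl-3,3-dimethoxypropan-1-ones and their acid cyclisation to isoflavones, which mirrors the biosynthetic aryl shift. Hot aqueous HCl in methanol then removes both MOM groups (9), the freed 2'-OH attacks the oxocarbenium ion formed from the acetal (O1–C2, 6-exo-trig) to give 10, and loss of methanol aromatises ring C. No stereocentre remains, because C-α of 8 becomes sp2 C3. The step needs ring B to migrate in preference to ring A and ring A to escape oxidation: ring B is the better migrating group through its para-methoxy group, the carbonyl is not ketalised in methanol without orthoformate so ring A has no path to migrate, and ring A carries no free phenol during the oxidation. The 2'-O-MOM group also blocks aurone formation.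

**Compound list**
1 | acetovanillone, 1-(4-hydroxy-3-methoxyphenyl)ethan-1-one | CC(=O)c1ccc(O)c(OC)c1 | starting material
2 | 4-acetyl-2-methoxyphenyl trifluoroacetate | CC(=O)c1ccc(OC(=O)C(F)(F)F)c(OC)c1 | intermediate
3 | 4-acetyl-6-methoxy-1,3-phenylene bis(trifluoroacetate) | CC(=O)c1cc(OC)c(OC(=O)C(F)(F)F)cc1OC(=O)C(F)(F)F | intermediate
4 | 1-(2,4-dihydroxy-5-methoxyphenyl)ethan-1-one | CC(=O)c1cc(OC)c(O)cc1O | intermediate
5 | 1-[5-methoxy-2,4-bis(methoxymethoxy)phenyl]ethan-1-one | CC(=O)c1cc(OC)c(OCOC)cc1OCOC | intermediate
6 | 3,4,5-trimethoxybenzaldehyde | COc1cc(C=O)cc(OC)c1OC | starting material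
7 | (E)-1-[5-methoxy-2,4-bis(methoxymethoxy)phenyl]-3-(3,4,5-trimethoxyphenyl)prop-2-en-1-one | COCOc1cc(OCOC)c(cc1OC)C(=O)/C=C/c1cc(OC)c(OC)c(OC)c1 | intermediate
8 | 1-[5-methoxy-2,4-bis(methoxymethoxy)phenyl]-3,3-dimethoxy-2-(3,4,5-trimethoxyphenyl)propan-1-one (racemic) | COCOc1cc(OCOC)c(cc1OC)C(=O)C(C(OC)OC)c1cc(OC)c(OC)c(OC)c1 | intermediate
9 | 1-(2,4-dihydroxy-5-methoxyphenyl)-3,3-dimethoxy-2-(3,4,5-trimethoxyphenyl)propan-1-one (racemic) | COc1cc(C(=O)C(C(OC)OC)c2cc(OC)c(OC)c(OC)c2)c(O)cc1O | intermediate
10 | 7-hydroxy-2,6-dimethoxy-3-(3,4,5-trimethoxyphenyl)chroman-4-one (racemic, mixture of diastereomers) | COc1cc2c(cc1O)OC(OC)C(c1cc(OC)c(OC)c(OC)c1)C2=O | intermediate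
11 | 7-hydroxy-6-methoxy-3-(3,4,5-trimethoxyphenyl)-4H-chromen-4-one | COc1cc2c(=O)c(-c3cc(OC)c(OC)c(OC)c3)coc2cc1O | target

**Totals**
Total step count: 4. Longest linear sequence: 4 steps (1 → 4 → 5 → 7 → 11).

**Steps most likely to fail**

Step 4 (key step). The shift of the 3,4,5-trimethoxyphenyl group may be slow. Oxidative attack on the electron-rich rings, migration of ring A, or loss of a MOM group before the oxidation could then take over. The fallback makes C3–C1' by cross-coupling on a finished chromone, so it does not depend on migratory aptitude. It sets out from compound 4. Alkylation of the non-chelated 4-OH (MOMCl, K2CO3, acetone, rt) should give 1-[2-hydroxy-5-methoxy-4-(methoxymethoxy)phenyl]ethan-1-one F1. Condensation with N,N-dimethylformamide dimethyl acetal at 90 °C should give (E)-3-(dimethylamino)-1-[2-hydroxy-5-methoxy-4-(methoxymethoxy)phenyl]prop-2-en-1-one F2. Iodine in CHCl3/pyridine should cyclise and iodinate it to 3-iodo-6-methoxy-7-(methoxymethoxy)-4H-chromen-4-one F3. Suzuki–Miyaura coupling with 3,4,5-trimethoxyphenylboronic acid F4 (Pd(PPh3)4, zerovalent palladium, Na2CO3, DME/H2O, 80 °C) should give 6-methoxy-7-(methoxymethoxy)-3-(3,4,5-trimethoxyphenyl)-4H-chromen-4-one F5. HCl in MeOH would then remove the MOM group and come back to the route at compound 11.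

Step 1. Cyclopalladation may be outrun by persulfate oxidation of the methoxy-bearing ring, or hydroxylation may be incomplete or occur at the hindered ortho position. The fallback installs the oxygen by electrophilic bromination followed by copper-catalysed substitution of the bromide. It sets out from compound 1. Acetylation (Ac2O, pyridine) should give 4-acetyl-2-methoxyphenyl acetate F6. Buffered nuclear bromination para to the methoxy group (Br2, NaOAc, AcOH, rt; the buffer suppresses side-chain bromination) should give 4-acetyl-5-bromo-2-methoxyphenyl acetate F7. Copper-catalysed hydroxylation of the aryl bromide (CuI, 1,10-phenanthroline, aq KOH, DMSO, 100 °C), with saponification of the acetate in the same pot, would come back to the route at compound 4.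

Step 3. Condensation of the hindered, electron-rich ketone enolate may be sluggish, so that Cannizzaro loss of the aldehyde and conjugate addition of alkoxide to the enone compete. The fallback forms the C-β–aryl bond instead of the C-α–C-β bond. It sets out from compound 5. N,N-Dimethylformamide dimethyl acetal at 100 °C should give (E)-3-(dimethylamino)-1-[5-methoxy-2,4-bis(methoxymethoxy)phenyl]prop-2-en-1-one F8. Conjugate addition of (3,4,5-trimethoxyphenyl)magnesium bromide F9, made from 5-bromo-1,2,3-trimethoxybenzene F10 and Mg in THF, followed by loss of dimethylamine on NH4Cl work-up, would come back to the route at compound 7.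

**Further compounds**
F1 | step 4 | 1-[2-hydroxy-5-methoxy-4-(methoxymethoxy)phenyl]ethan-1-one | CC(=O)c1cc(OC)c(OCOC)cc1O
F2 | step 4 | (E)-3-(dimethylamino)-1-[2-hydroxy-5-methoxy-4-(methoxymethoxy)phenyl]prop-2-en-1-one | CN(C)/C=C/C(=O)c1cc(OC)c(OCOC)cc1O
F3 | step 4 | 3-iodo-6-methoxy-7-(methoxymethoxy)-4H-chromen-4-one | COCOc1cc2occ(I)c(=O)c2cc1OC
F4 | step 4 | 3,4,5-trimethoxyphenylboronic acid | COc1cc(B(O)O)cc(OC)c1OC
F5 | step 4 | 6-methoxy-7-(methoxymethoxy)-3-(3,4,5-trimethoxyphenyl)-4H-chromen-4-one | COCOc1cc2occ(-c3cc(OC)c(OC)c(OC)c3)c(=O)c2cc1OC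
F6 | step 1 | 4-acetyl-2-methoxyphenyl acetate | CC(=O)Oc1ccc(C(C)=O)cc1OC
F7 | step 1 | 4-acetyl-5-bromo-2-methoxyphenyl acetate | CC(=O)Oc1cc(Br)c(C(C)=O)cc1OC
F8 | step 3 | (E)-3-(dimethylamino)-1-[5-methoxy-2,4-bis(methoxymethoxy)phenyl]prop-2-en-1-one | CN(C)/C=C/C(=O)c1cc(OC)c(OCOC)cc1OCOC
F9 | step 3 | (3,4,5-trimethoxyphenyl)magnesium bromide | COc1cc([Mg]Br)cc(OC)c1OC
F10 | step 3 | 5-bromo-1,2,3-trimethoxybenzene | COc1cc(Br)cc(OC)c1OC
A1 | direct plan | isovanillin (3-hydroxy-4-methoxybenzaldehyde) | COc1ccc(C=O)cc1O
A2 | direct plan | 3-hydroxy-4-methoxyphenyl formate | COc1ccc(OC=O)cc1O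
A3 | direct plan | 4-methoxybenzene-1,3-diol | COc1ccc(O)cc1O
A4 | direct plan | 3,4,5-trimethoxyphenylacetic acid | COc1cc(CC(=O)O)cc(OC)c1OC
A5 | direct plan | 1-(2,4-dihydroxy-5-methoxyphenyl)-2-(3,4,5-trimethoxyphenyl)ethan-1-one | COc1cc(C(=O)Cc2cc(OC)c(OC)c(OC)c2)c(O)cc1O
A6 | direct plan | (E)-3-(dimethylamino)-1-(2,4-dihydroxy-5-methoxyphenyl)-2-(3,4,5-trimethoxyphenyl)prop-2-en-1-one | COc1cc(C(=O)/C(=C/N(C)C)c2cc(OC)c(OC)c(OC)c2)c(O)cc1O
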